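**Retrosynthetic overview**
- The target is unmasked last from its pentamethyl ether by BBr3 cleavage of five O–CH3 bonds.
- Feature: in ring A, C4a (bearing the C4 carbonyl) and C8a (bearing O1) are adjacent carbons lying between the C5 oxygen and the C8 benzyl group. Ring C is therefore cut at C4a–C4, C8a–O1 and O1–C2, giving a C4a≡C8a aryne and 3-(3,4-dimethoxyphenyl)propiolic acid.
- The aryne comes from an ortho-silyl aryl triflate. Silicon is put on C4a by carbamate-directed ortho-lithiation of 2-(4-methoxybenzyl)-3,5-dimethoxyphenol, because electrophilic halogenation could not reliably tell this C–H from the equally activated one para to the hydroxyl.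
- The benzylphenol comes from 2-hydroxy-4,6-dimethoxybenzaldehyde by aryl Grignard addition and ionic deoxygenation; the acid comes from the aryl alkyne and CO2.
- Ring order: ring A, ring B and the benzyl ring are bought; ring C is the only ring made, in step 7.

Key step: step 7

Assumption: carbinol 3 is made and used as the racemate (its one stereocentre is removed in step 2), 2 is taken as the commercial THF solution, and the target has no stereocentre.

**Route**

Step 1
Reactants: 1 2-hydroxy-4,6-dimethoxybenzaldehyde; 2 4-methoxyphenylmagnesium bromide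
Product: 3 2-[hydroxy(4-methoxyphenyl)methyl]-3,5-dimethoxyphenol (racemic)
Conditions: 2 (2.5 equiv), THF, 0 °C to rt; sat. aq. NH4Cl
Reagents that add atoms: none
Why: Grignard 1,2-addition to the aldehyde: the first equivalent of 2 deprotonates the phenol (releasing anisole), the bromomagnesium phenoxide chelates the carbonyl oxygen and the second equivalent adds to give the carbinol, whose single stereocentre is formed racemic and is erased in step 2.

Step 2
Reactants: 3 2-[hydroxy(4-methoxyphenyl)methyl]-3,5-dimethoxyphenol
Product: 4 2-(4-methoxybenzyl)-3,5-dimethoxyphenol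
Conditions: Et3SiH (excess), TFA, CH2Cl2, 0 °C
Reagents that add atoms: none
Why: Ionic hydrogenation (Et3SiH/TFA deoxygenation of a diarylmethanol): acid ionises the carbinol to a diarylmethyl cation stabilised by both electron-rich rings, and the silane hydride, kept in excess so that it outruns Friedel–Crafts capture by a second arene, reduces it to the CH2 group.

Step 3
Reactants: 4 2-(4-methoxybenzyl)-3,5-dimethoxyphenol
Product: 5 2-(4-methoxybenzyl)-3,5-dimethoxyphenyl N-isopropylcarbamate
Conditions: i-PrNCO, Et3N (cat.), CH2Cl2, rt
Reagents that add atoms: isopropyl isocyanate CC(C)N=C=O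
Why: Amine-catalysed addition of the phenol to the isocyanate (O-carbamoylation) gives a secondary carbamate that is a strong metalation director anchored on the phenol oxygen and is later removable under mild base.

Step 4
Reactants: 5 2-(4-methoxybenzyl)-3,5-dimethoxyphenyl N-isopropylcarbamate
Product: 9 2-(4-methoxybenzyl)-3,5-dimethoxy-6-(trimethylsilyl)phenyl N-isopropylcarbamate, via N-silyl carbamate 6 (not isolated), via aryllithium 7 (not isolated), via bis-silyl carbamate 8 (not isolated)
Conditions: TMSOTf, TMEDA, Et2O, 0 °C to rt; n-BuLi, TMEDA, −78 °C; TMSCl, −78 °C to rt; aq. NaHSO4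
Reagents that add atoms: chlorotrimethylsilane C[Si](C)(C)Cl; trimethylsilyl trifluoromethanesulfonate C[Si](C)(C)OS(=O)(=O)C(F)(F)F (its silyl group sits on nitrogen in 6, 7 and 8 and is lost on work-up)
Why: Directed ortho-metalation with in situ N-silyl protection of the secondary carbamate: at −78 °C the n-BuLi–TMEDA complex bound to the carbamate should remove C6–H, the only ring hydrogen ortho to the carbamate and also flanked by the C5 methoxy group, in preference to C4–H (between two weaker methoxy directors) and to the crowded diarylmethane CH2; TMSCl traps the aryllithium and the acidic wash removes the N-silyl group.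

Step 5
Reactants: 9 2-(4-methoxybenzyl)-3,5-dimethoxy-6-(trimethylsilyl)phenyl N-isopropylcarbamate
Product: 11 2-(4-methoxybenzyl)-3,5-dimethoxy-6-(trimethylsilyl)phenyl trifluoromethanesulfonate, via ortho-silylphenol 10 (not isolated)
Conditions: Et2NH, DBU, MeCN, 40 °C; then PhNTf2, rt
Reagents that add atoms: N-phenylbis(trifluoromethanesulfonimide) O=S(=O)(N(c1ccccc1)S(=O)(=O)C(F)(F)F)C(F)(F)F
Why: Base-induced E1cB cleavage of the N–H carbamate (DBU, with Et2NH scavenging the isocyanate as a urea) frees the ortho-silyl phenoxide, which is O-sulfonylated in the same pot by PhNTf2, all under non-acidic conditions that spare the electron-rich C–Si bond from protodesilylation.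

Step 6
Reactants: 12 4-ethynyl-1,2-dimethoxybenzene
Product: 14 3-(3,4-dimethoxyphenyl)propiolic acid, via lithium acetylide 13 (not isolated)
Conditions: n-BuLi, THF, −78 °C; CO2; aq. HCl
Reagents that add atoms: carbon dioxide O=C=O
Why: Deprotonation of the terminal alkyne and carboxylation of the lithium acetylide with CO2 is the standard route to 3-arylpropiolic acids, and the two aryl methyl ethers are inert to n-BuLi at −78 °C.

Step 7
Reactants: 11 2-(4-methoxybenzyl)-3,5-dimethoxy-6-(trimethylsilyl)phenyl trifluoromethanesulfonate; 14 3-(3,4-dimethoxyphenyl)propiolic acid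
Product: 17 8-(4-methoxybenzyl)-5,7,3',4'-tetramethoxyflavone, via aryne 15 (not isolated), via hydroxy ynone 16 (not isolated)
Conditions: CsF, THF, 125 °C, sealed tube
Reagents that add atoms: none
Why: Fluoride attacks silicon of 11 and triflate leaves to give aryne 15; the cesium carboxylate of 14 adds through oxygen at C8a, the resulting C4a aryl anion attacks the ester carbonyl through a four-membered alkoxide that opens to the ortho-acyl phenoxide 16 (net insertion of the aryne into the acid C–O bond), and this phenoxide then adds to the ynone β-carbon. The closest known reaction type is the fluoride-mediated C–O insertion of arynes into carboxylic acids, which gives ortho-hydroxyaryl ketones and, with 3-arylpropiolic acids, flavones directly. Ring C is closed by 6-endo-dig oxa-Michael addition (O1–C2), favoured over 5-exo-dig closure to an aurone because the ynone is polarised for attack at the β-carbon. No stereocentre is formed. The step needs oxygen to bond at C8a and not at C4a: the C5 methoxy group next to C4a withdraws inductively, so the aryne is distorted for attack at the distal carbon C8a with charge building at C4a, and the C8 benzyl group offers only modest steric opposition. It also needs acyl transfer to outrun protonation of the aryl anion, which the aprotic medium, the high temperature and the intramolecular four-membered transition state should secure.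

Step 8
Reactants: 17 8-(4-methoxybenzyl)-5,7,3',4'-tetramethoxyflavone
Product: 18 8-(4-hydroxybenzyl)luteolin
Conditions: BBr3 (excess), CH2Cl2, −78 °C to rt; ice-water
Reagents that add atoms: none
Why: Exhaustive Lewis acid ether cleavage (BBr3 demethylation): each aryl methyl ether is complexed by boron and demethylated by bromide in an SN2 step, the chelated 5-O-methyl first, under anhydrous conditions at or below rt in which the pyrone ring stays closed so that the C8 benzyl group cannot be exchanged to C6 by Wessely–Moser isomerisation.

**Compound list**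

1 | 2-hydroxy-4,6-dimethoxybenzaldehyde | COc1cc(O)c(C=O)c(OC)c1 | starting material
2 | 4-methoxyphenylmagnesium bromide (THF solution) | COc1ccc([Mg]Br)cc1 | starting material
3 | 2-[hydroxy(4-methoxyphenyl)methyl]-3,5-dimethoxyphenol (racemic) | COc1ccc(C(O)c2c(O)cc(OC)cc2OC)cc1 | intermediate
4 | 2-(4-methoxybenzyl)-3,5-dimethoxyphenol | COc1ccc(Cc2c(O)cc(OC)cc2OC)cc1 | intermediate
5 | 2-(4-methoxybenzyl)-3,5-dimethoxyphenyl N-isopropylcarbamate | COc1ccc(Cc2c(OC(=O)NC(C)C)cc(OC)cc2OC)cc1 | intermediate
6 | 2-(4-methoxybenzyl)-3,5-dimethoxyphenyl N-isopropyl-N-(trimethylsilyl)carbamate | COc1ccc(Cc2c(OC(=O)N(C(C)C)[Si](C)(C)C)cc(OC)cc2OC)cc1 | intermediate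
7 | {2-[N-isopropyl-N-(trimethylsilyl)carbamoyloxy]-4,6-dimethoxy-3-(4-methoxybenzyl)phenyl}lithium | COc1ccc(Cc2c(OC(=O)N(C(C)C)[Si](C)(C)C)c([Li])c(OC)cc2OC)cc1 | intermediate
8 | 2-(4-methoxybenzyl)-3,5-dimethoxy-6-(trimethylsilyl)phenyl N-isopropyl-N-(trimethylsilyl)carbamate | COc1ccc(Cc2c(OC(=O)N(C(C)C)[Si](C)(C)C)c([Si](C)(C)C)c(OC)cc2OC)cc1 | intermediate
9 | 2-(4-methoxybenzyl)-3,5-dimethoxy-6-(trimethylsilyl)phenyl N-isopropylcarbamate | COc1ccc(Cc2c(OC(=O)NC(C)C)c([Si](C)(C)C)c(OC)cc2OC)cc1 | intermediate
10 | 2-(4-methoxybenzyl)-3,5-dimethoxy-6-(trimethylsilyl)phenol (present as its phenoxide) | COc1ccc(Cc2c(O)c([Si](C)(C)C)c(OC)cc2OC)cc1 | intermediate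
11 | 2-(4-methoxybenzyl)-3,5-dimethoxy-6-(trimethylsilyl)phenyl trifluoromethanesulfonate | COc1cc(OC)c(Cc2ccc(OC)cc2)c(OS(=O)(=O)C(F)(F)F)c1[Si](C)(C)C | intermediate
12 | 4-ethynyl-1,2-dimethoxybenzene | C#Cc1ccc(OC)c(OC)c1 | starting material
13 | lithium (3,4-dimethoxyphenyl)acetylide | COc1ccc(C#C[Li])cc1OC | intermediate
14 | 3-(3,4-dimethoxyphenyl)propiolic acid | COc1ccc(C#CC(=O)O)cc1OC | intermediate
15 | 4,6-dimethoxy-3-(4-methoxybenzyl)benzyne (1,2-didehydrobenzene) | COC1=CC(OC)=C(Cc2ccc(OC)cc2)C#C1 | intermediate
16 | 3-(3,4-dimethoxyphenyl)-1-[2-hydroxy-4,6-dimethoxy-3-(4-methoxybenzyl)phenyl]prop-2-yn-1-one (present as its cesium phenoxide) | COc1ccc(Cc2c(O)c(C(=O)C#Cc3ccc(OC)c(OC)c3)c(OC)cc2OC)cc1 | intermediate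
17 | 8-(4-methoxybenzyl)-5,7,3',4'-tetramethoxyflavone | O=c1cc(-c2ccc(OC)c(OC)c2)oc2c(Cc3ccc(OC)cc3)c(OC)cc(OC)c12 | intermediate
18 | 8-(4-hydroxybenzyl)luteolin | O=c1cc(-c2ccc(O)c(O)c2)oc2c(Cc3ccc(O)cc3)c(O)cc(O)c12 | target

**Step count**

Total steps: 8. Longest linear sequence: 7 steps (steps 1, 2, 3, 4, 5, 7, 8); step 6 is the one-step side branch.

**Steps most likely to fail**

1. Step 7. Several processes could divert it:
   - proton capture by the C4a aryl anion before acyl transfer, which stops at the aryl ester;
   - carboxylate attack at the wrong aryne carbon;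
   - thermal decarboxylation of the propiolate;
   - 5-exo closure of the phenoxide.

   The fallback sets out from 4 and returns at 17, building ring C by the chalcone route. C-Acetylation of 4 ortho to the hydroxyl by the boron-mediated Fries route (Ac2O, BF3·OEt2, 90 °C, the acetyl group held at C6 as its difluoroboron chelate) would give 1-[2-hydroxy-4,6-dimethoxy-3-(4-methoxybenzyl)phenyl]ethanone F1. Claisen–Schmidt condensation with 3,4-dimethoxybenzaldehyde (KOH, EtOH, rt) would give (E)-3-(3,4-dimethoxyphenyl)-1-[2-hydroxy-4,6-dimethoxy-3-(4-methoxybenzyl)phenyl]prop-2-en-1-one F2. Oxidative cyclisation of this 2'-hydroxychalcone (I2 cat., DMSO, 130 °C) would give 17; the only free hydroxyl is the one next to the benzyl group, so the ring can close only one way.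

2. Step 4. The base may deprotonate the diarylmethane CH2 and trigger a 1,4-carbamoyl shift, metalate C4 between the two methoxy groups, or allow anionic Fries migration before the silyl chloride arrives. The fallback sets out from 4 and returns at 11, bypassing 5 to 9. Amine-mediated ortho-selective bromination (NBS, i-Pr2NH cat., CH2Cl2, 0 °C), in which the N-bromoamine is delivered by hydrogen bonding to the phenol, would give 2-bromo-3,5-dimethoxy-6-(4-methoxybenzyl)phenol F3. O-Silylation (HMDS, THF, reflux) would give [2-bromo-3,5-dimethoxy-6-(4-methoxybenzyl)phenoxy]trimethylsilane F4. Bromine–lithium exchange (n-BuLi, THF, −78 °C) followed by 1,3 O-to-C silyl shift (retro-Brook rearrangement) would give the lithium phenoxide of 10, which Tf2O converts to 11.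

3. Step 8. Cleavage may stall at the least activated ethers, or acid may promote loss or migration of the 4-hydroxybenzyl group through a para-quinone methide once the phenols are free. The fallback sets out from 17 and ends at 18: nucleophilic demethylation under basic conditions (NaSEt in excess, DMF, 130 °C; aq. HCl work-up). Thiolate attacks each methyl carbon by SN2 while the product is held as its poly-phenoxide, which is a poor acceptor for ring-opening conjugate addition and cannot ionise at the benzylic carbon. No further compound is made on this way (F0).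

Further compounds
F1 | step 7 | 1-[2-hydroxy-4,6-dimethoxy-3-(4-methoxybenzyl)phenyl]ethanone | COc1ccc(Cc2c(O)c(C(C)=O)c(OC)cc2OC)cc1
F2 | step 7 | (E)-3-(3,4-dimethoxyphenyl)-1-[2-hydroxy-4,6-dimethoxy-3-(4-methoxybenzyl)phenyl]prop-2-en-1-one | COc1ccc(Cc2c(O)c(C(=O)/C=C/c3ccc(OC)c(OC)c3)c(OC)cc2OC)cc1
F3 | step 4 | 2-bromo-3,5-dimethoxy-6-(4-methoxybenzyl)phenol | COc1ccc(Cc2c(O)c(Br)c(OC)cc2OC)cc1
F4 | step 4 | [2-bromo-3,5-dimethoxy-6-(4-methoxybenzyl)phenoxy]trimethylsilane | COc1ccc(Cc2c(O[Si](C)(C)C)c(Br)c(OC)cc2OC)cc1
F0 | step 8 | none | none
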